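**Target:** 5,7-dihydroxy-3,6,8-trimethoxy-2-(4-methoxyphenyl)-4H-chromen-4-one (compound 14).

## Analysis of the target

The target is a flavone: a benzene ring A fused to a 4-pyranone ring C, with a 4-methoxyphenyl ring B on C2. Ring A carries oxygen on all four of its free carbons, hydroxyl at C5 and C7 and methoxy at C6 and C8, and C3 of ring C carries a further methoxy group. The molecule has no stereocenter, so all selectivity questions are about position and about which oxygens end up free. The sensitive parts are the pyranone, which opens at C2 under strongly nucleophilic base, and ring A, which oxidises easily once both phenols are free. Because only two of the six ether or phenol oxygens finish as hydroxyls, they have to be marked out from the beginning and not produced by a late, unselective demethylation. The real difficulty is to assemble a hexasubstituted benzene ring and a tetrasubstituted C2=C3 double bond bearing a methoxy group in a controlled order. Two features of the structure carry the plan: C3 and its methoxy group form a one-carbon unit that sits between C4 and C2, and ring A has a local mirror plane through C7 and C4a that makes C5/C8a and C6/C8 pairwise equivalent as long as the oxygens on C5 and C8a bear the same acyl group. A 2,6-bis(4-methoxybenzoyloxy)benzoyl unit therefore already contains C4, C4a to C8a, O1, C2 and ring B (the last three twice), so that only C3 has to be added.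

## Retrosynthetic reasoning

**14 ⇒ 13 ⇒ 12.** The two phenols are unmasked last. The C7 O–benzyl bond of 13 is cut by hydrogenolysis and the C5 O–acyl bond of 12 by mild basic methanolysis. The two masks differ for a reason: the benzyl ether is needed from the first step to steer the substitution of ring A, and the C5 ester is simply the unused half of the symmetric key-step precursor. The ester goes first, while C7 is still protected, so that the final step is neutral and the electron-rich diphenol 14 never meets base.

**12 ⇒ 11 ⇒ 8 + 10.** Ring C is cut at the C2=C3 double bond and at the C3–C4 single bond. This removes C3 together with its methoxy group as the one-carbon ylide 10 and leaves the acid chloride 8. In 8 the O1–C2 bond and the C2–aryl bond already exist as an aryl ester, and C4 is the acyl chloride carbon on C4a. Cutting here rather than at O1–C8a or C4–C4a means no bond to ring A has to be made after the ring is fully substituted, and no oxidation at C3 is needed afterwards. Because 8 is symmetric, either ester can supply O1, C2 and ring B, and the other stays as the C5 protecting group. The forward reaction must acylate the ylide at the acid chloride in the presence of two aryl esters and then olefinate one ester carbonyl intramolecularly (via 11).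

**8 ⇒ 7 ⇒ 5 + 6.** The acyl chloride is traced to acid 7, and the two ester C–O bonds are cut to give the dihydroxy acid 5 and two equivalents of 6. Symmetry removes any need to distinguish the two phenols; the forward step only has to acylate both.

**5 ⇒ 4.** The bond between ring A and the carboxyl carbon is cut. Diol 4 has a single ring C–H, ortho to both hydroxyls, so a phenoxide carboxylation can only go there and regiochemistry is not a question.

**4 ⇒ 3 ⇒ 2 ⇒ 1.** The two new C–O bonds of 4 are traced to the C–Br bonds of 3, and these to C–H bonds of 2. In 2 each of the two outer free positions is para to one methoxy group and ortho to the other, while the central benzyloxy oxygen, flanked on both sides, is twisted out of conjugation; electrophilic bromination should therefore take exactly the two positions needed. The free phenol 1 would direct para to itself, which is why it is benzylated first; the same benzyl group later serves as the C7 mask.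

**10 ⇒ 9.** The ylide is made by deprotonating the phosphonium salt 9 in the flask of the key step.

## Alternatives that were turned down

Alternative 1: Here O1–C8a, C4–C4a and O1–C2 are cut, so that ring A comes from an aryne and C2–C3–C4 with ring B from a β-methoxy acrylic acid. In the forward step, fluoride-induced elimination from 3,5-bis(benzyloxy)-4-methoxy-2-(trimethylsilyl)phenyl trifluoromethanesulfonate (A2) releases the aryne. The carboxylate of (2Z)-2,3-dimethoxy-3-(4-methoxyphenyl)prop-2-enoic acid (A3) adds through oxygen at the aryne carbon remote from the flanking benzyloxy group. The geometry of the double bond in A3 does not matter, because it is lost in the addition–elimination that closes the ring. The aryl anion formed next to the benzyloxy group takes over the acyl group, a net insertion into the acid C–O bond. The phenoxide then closes ring C by conjugate addition and loss of the β-methoxy group, giving 5,7-bis(benzyloxy)-3,6-dimethoxy-2-(4-methoxyphenyl)-4H-chromen-4-one (A1).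

- For: three bonds form in one mild operation; the route is convergent; the regiochemistry follows from the polarisation of an alkoxy-flanked aryne; C3–OMe and ring B arrive together; one hydrogenolysis would free both phenols.
- Against: A1 has hydrogen at C8. Regiocontrol of the insertion needs an aryne with an alkoxy group on one flank only, so the C8 methoxy group cannot be carried through. It would have to be added afterwards by halogenation at C8 and a metal-mediated methoxylation, two more steps on an advanced, electron-rich flavone whose ring B competes for electrophiles. A2 needs a multistep preparation (ortho-silyl aryl triflate on a trioxygenated ring), the acid A3 has to be made separately as well, and plain O-arylation of the acid without the acyl shift is a standard side path.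
- Comparison: on mildness and convergence this is at least as strong as the chosen route. The chosen route offers instead all six oxygens in their final positions before ring closure, a ring-A precursor made from 1 by ordinary aromatic chemistry, and symmetry that removes every regiochemical question.

Alternative 2: Here C4–C4a, C3–C4 and O1–C2 are cut. Ring A comes from 5-(benzyloxy)-2-iodo-4,6-dimethoxybenzene-1,3-diol (A5), C2, C3 and ring B from 1-ethynyl-4-methoxybenzene (A6), and C4 from carbon monoxide (A7). In the forward step a palladium–phosphine catalyst in a secondary amine solvent under A7 effects oxidative addition into the C–I bond, carbonyl insertion and coupling with A6 to an alkynyl ketone. One ortho phenol then adds 6-endo to give 7-(benzyloxy)-5-hydroxy-6,8-dimethoxy-2-(4-methoxyphenyl)-4H-chromen-4-one (A4).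

- For: A5 is one iodination away from diol 4, so this path reaches the flavone core in fewer steps, with no carboxylation, aroylation or acid chloride. It is catalytic, the C5 hydroxyl emerges free, and the symmetric diol offers a phenol on either side.
- Against: A4 has hydrogen at C3. The C3 methoxy group would have to be installed by oxidising C3–H of a finished, electron-rich flavone with a free C5 hydroxyl (protection, C3 oxygenation, selective O-methylation), about three further steps. The 5-exo closure to the aurone isomer competes, and the doubly ortho-substituted, electron-rich iodide with free phenols is a poor partner for oxidative addition and is prone to oxidation.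
- Comparison: stronger than the chosen route in catalytic economy and in length up to the ring system, weaker because it stops one oxidation level short at C3. The chosen route brings C3 in with its oxygen attached.

Alternative 3: Here only O1–C8a is cut. In the forward step the enol of 1-[4-(benzyloxy)-2,6-dibromo-3,5-dimethoxyphenyl]-2-methoxy-3-(4-methoxyphenyl)propane-1,3-dione (A9) is O-arylated intramolecularly under copper catalysis with a chelating nitrogen ligand and a carbonate base in a dipolar aprotic solvent (Ullmann-type). Either bromine can serve, and the product is 7-(benzyloxy)-5-bromo-3,6,8-trimethoxy-2-(4-methoxyphenyl)-4H-chromen-4-one (A8).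

- For: it uses the same ring-A symmetry, carries C3–OMe, and could start from the dibromide 3 of the chosen route. Copper-catalysed closure of 2-haloaryl 1,3-diketones to chromones is better precedented than an ester Wittig with a fully substituted ylide.
- Against: A8 keeps bromine at C5. Turning it into a hydroxyl on the finished chromone needs a metal-catalysed hydroxylation under hot hydroxide, which attacks C2 of the pyranone, and hydrodebromination competes. Building A9 means acylating an α-methoxy ketone enolate with a doubly ortho-brominated aroyl electrophile, which is hindered and open to O-acylation.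
- Comparison: equal in its use of symmetry and stronger in precedent for the ring closure. The chosen route has the C5 oxygen present from the start as an ester that carbonate in methanol removes, so no C–O bond is made after ring C exists.

Key step: step 7

Remark: ylide 10 is generated and consumed in the flask of step 7, so its formation is not counted as a separate step.

## Route

Step 1
Reactants: 1 2,6-dimethoxyphenol
Product: 2 2-(benzyloxy)-1,3-dimethoxybenzene
Conditions: BnBr, K2CO3, DMF, 60 °C
Reagents that add atoms: benzyl bromide, BrCc1ccccc1
Why: Williamson ether synthesis; the phenol is the only acidic site and a benzylic bromide alkylates its potassium phenoxide readily.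

Step 2
Reactants: 2 2-(benzyloxy)-1,3-dimethoxybenzene
Product: 3 3-(benzyloxy)-1,5-dibromo-2,4-dimethoxybenzene
Conditions: NBS (2.1 equiv), MeCN, 0 °C to rt, dark
Reagents that add atoms: N-bromosuccinimide, O=C1CCC(=O)N1Br
Why: Electrophilic aromatic bromination; each outer free position is para to one methoxy group and ortho to the other, whereas the remaining position is meta to both and para only to the twisted, flanked benzyloxy oxygen, so two equivalents should stop at the 1,5-dibromide. The unactivated benzyl ring and, under ionic conditions in the dark, the benzylic CH2 should not react.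

Step 3
Reactants: 3 3-(benzyloxy)-1,5-dibromo-2,4-dimethoxybenzene
Product: 4 5-(benzyloxy)-4,6-dimethoxybenzene-1,3-diol
Conditions: KOH, Pd2(dba)3 (cat.), tBuXPhos (cat.), 1,4-dioxane/H2O, 100 °C, argon; then aq. HCl
Reagents that add atoms: potassium hydroxide, [K+].[OH-]
Why: Palladium-catalysed hydroxylation of aryl bromides (C–O cross-coupling at zerovalent palladium with a bulky biaryl phosphine); each bromide has a single ortho substituent, and excess hydroxide holds the product as the phenoxide, which the bulky ligand keeps from coupling to a diaryl ether. The diol is oxidation-prone and should be acidified and carried on under inert gas.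

Step 4
Reactants: 4 5-(benzyloxy)-4,6-dimethoxybenzene-1,3-diol
Product: 5 4-(benzyloxy)-2,6-dihydroxy-3,5-dimethoxybenzoic acid
Conditions: KHCO3 (excess), CO2 (1 atm), glycerol, 130 °C; then aq. HCl, 0 °C
Reagents that add atoms: carbon dioxide, O=C=O
Why: Kolbe–Schmitt carboxylation; the potassium phenoxide has one ring C–H, ortho to both phenolic oxygens and para to the third oxygen, so the carboxyl group can only enter there. The product should stay as its chelated potassium salt until cold acidification, which limits decarboxylation.

Step 5
Reactants: 5 4-(benzyloxy)-2,6-dihydroxy-3,5-dimethoxybenzoic acid; 6 4-methoxybenzoyl chloride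
Product: 7 4-(benzyloxy)-3,5-dimethoxy-2,6-bis[(4-methoxybenzoyl)oxy]benzoic acid
Conditions: 6 (2.5 equiv), pyridine, DMAP (cat.), CH2Cl2, 0 °C to rt; then H2O/pyridine, rt; aq. HCl
Reagents that add atoms: 4-methoxybenzoyl chloride (compound 6), COc1ccc(cc1)C(Cl)=O
Why: O-acylation of phenols by an acid chloride under nucleophilic catalysis; the two phenols are equivalent. Should the hindered carboxyl group be acylated as well, that anhydride link either passes its 4-methoxybenzoyl group to a phenol or is hydrolysed in the aqueous pyridine quench, returning the free acid.

Step 6
Reactants: 7 4-(benzyloxy)-3,5-dimethoxy-2,6-bis[(4-methoxybenzoyl)oxy]benzoic acid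
Product: 8 4-(benzyloxy)-3,5-dimethoxy-2,6-bis[(4-methoxybenzoyl)oxy]benzoyl chloride
Conditions: (COCl)2, DMF (cat.), CH2Cl2, 0 °C to rt; concentrate, use crude
Reagents that add atoms: oxalyl chloride, ClC(=O)C(Cl)=O
Why: Acid chloride formation through the chloroiminium species from oxalyl chloride and catalytic DMF; aryl esters, aryl ethers and the benzyl ether tolerate these conditions, and the gaseous by-products allow the crude chloride to be used directly.

Step 7
Reactants: 8 4-(benzyloxy)-3,5-dimethoxy-2,6-bis[(4-methoxybenzoyl)oxy]benzoyl chloride; 9 (methoxymethyl)triphenylphosphonium chloride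
Product: 12 7-(benzyloxy)-3,6,8-trimethoxy-2-(4-methoxyphenyl)-4-oxo-4H-chromen-5-yl 4-methoxybenzoate, via (methoxymethylene)triphenylphosphorane 10 (not isolated), via alpha-methoxy acyl ylide 11 (not isolated)
Conditions: 9 (2.1 equiv), KN(SiMe3)2 (2.0 equiv), THF, 0 °C; then 8 added slowly, −78 °C to rt; then toluene, 110 °C
Reagents that add atoms: (methoxymethyl)triphenylphosphonium chloride (compound 9), [Cl-].COC[P+](c1ccccc1)(c1ccccc1)c1ccccc1
Why: The first equivalent of ylide 10 adds to the acyl chloride carbon of 8 and expels chloride, forming the C3–C4 bond, and the second equivalent deprotonates the resulting acylphosphonium salt (transylidation) to give the carbonyl-stabilised ylide 11 and return one equivalent of 9. On heating, the ylide carbon of 11 attacks the carbonyl of one neighbouring 4-methoxybenzoate in a 6-exo-trig closure, and the oxaphosphetane collapses with loss of the phosphine oxide to form the C2=C3 double bond and ring C. If the tetrahedral intermediate instead expels the phenoxide (acyl transfer), the phenoxide can re-add to the new ketone and the same phosphine oxide elimination leads to the same chromone, so both paths converge. The closest known reaction type is chromone synthesis by C-acylation of a phosphorane with an O-acylsalicylic acid derivative followed by intramolecular Wittig olefination of the aryl ester carbonyl; the alpha-methoxy group is a new substituent on the ylide, which makes the ylide carbon more electron-rich but fully substituted. No stereocenter is formed and the new double bond is endocyclic, so its geometry is fixed by the ring. The selectivity needed is attack at the acid chloride before any ester; it should follow from the much higher electrophilicity of the acid chloride at −78 °C, from slow addition of 8 to no more than two equivalents of 10 made with a slight deficit of base, and from the donor methoxy groups that deactivate the ester carbonyls. After that the only nucleophile left is the stabilised ylide 11, which reaches an ester only intramolecularly; the two esters are equivalent, and the one not used remains as the C5 protecting group.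

Step 8
Reactants: 12 7-(benzyloxy)-3,6,8-trimethoxy-2-(4-methoxyphenyl)-4-oxo-4H-chromen-5-yl 4-methoxybenzoate
Product: 13 7-(benzyloxy)-5-hydroxy-3,6,8-trimethoxy-2-(4-methoxyphenyl)-4H-chromen-4-one
Conditions: K2CO3, MeOH/THF, rt
Reagents that add atoms: none
Why: Base-mediated transesterification (methanolysis) of an aryl ester; the C5 phenoxide, peri to the C4 carbonyl, is a good leaving group, so carbonate in methanol at room temperature should suffice without opening the pyranone or touching the benzyl ether.

Step 9
Reactants: 13 7-(benzyloxy)-5-hydroxy-3,6,8-trimethoxy-2-(4-methoxyphenyl)-4H-chromen-4-one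
Product: 14 5,7-dihydroxy-3,6,8-trimethoxy-2-(4-methoxyphenyl)-4H-chromen-4-one
Conditions: H2 (1 atm), 10% Pd/C, EtOAc/MeOH, rt
Reagents that add atoms: none
Why: Hydrogenolysis of a benzyl aryl ether over palladium on carbon; the conjugated, tetrasubstituted C2=C3 double bond and the aryl methyl ethers should be inert at atmospheric pressure, and the neutral conditions spare the electron-rich product.

## Compound list

1 | 2,6-dimethoxyphenol | COc1cccc(OC)c1O | starting material
2 | 2-(benzyloxy)-1,3-dimethoxybenzene | COc1cccc(OC)c1OCc1ccccc1 | intermediate
3 | 3-(benzyloxy)-1,5-dibromo-2,4-dimethoxybenzene | COc1c(Br)cc(Br)c(OC)c1OCc1ccccc1 | intermediate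
4 | 5-(benzyloxy)-4,6-dimethoxybenzene-1,3-diol | COc1c(O)cc(O)c(OC)c1OCc1ccccc1 | intermediate
5 | 4-(benzyloxy)-2,6-dihydroxy-3,5-dimethoxybenzoic acid | COc1c(O)c(C(O)=O)c(O)c(OC)c1OCc1ccccc1 | intermediate
6 | 4-methoxybenzoyl chloride | COc1ccc(cc1)C(Cl)=O | starting material
7 | 4-(benzyloxy)-3,5-dimethoxy-2,6-bis[(4-methoxybenzoyl)oxy]benzoic acid | COc1ccc(cc1)C(=O)Oc1c(OC)c(OCc2ccccc2)c(OC)c(OC(=O)c2ccc(OC)cc2)c1C(O)=O | intermediate
8 | 4-(benzyloxy)-3,5-dimethoxy-2,6-bis[(4-methoxybenzoyl)oxy]benzoyl chloride | COc1ccc(cc1)C(=O)Oc1c(OC)c(OCc2ccccc2)c(OC)c(OC(=O)c2ccc(OC)cc2)c1C(Cl)=O | intermediate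
9 | (methoxymethyl)triphenylphosphonium chloride | [Cl-].COC[P+](c1ccccc1)(c1ccccc1)c1ccccc1 | starting material
10 | (methoxymethylene)triphenylphosphorane | COC=P(c1ccccc1)(c1ccccc1)c1ccccc1 | intermediate
11 | 5-(benzyloxy)-4,6-dimethoxy-2-[methoxy(triphenylphosphoranylidene)acetyl]-1,3-phenylene bis(4-methoxybenzoate) (alpha-methoxy acyl ylide) | COc1ccc(cc1)C(=O)Oc1c(OC)c(OCc2ccccc2)c(OC)c(OC(=O)c2ccc(OC)cc2)c1C(=O)C(OC)=P(c1ccccc1)(c1ccccc1)c1ccccc1 | intermediate
12 | 7-(benzyloxy)-3,6,8-trimethoxy-2-(4-methoxyphenyl)-4-oxo-4H-chromen-5-yl 4-methoxybenzoate | COc1ccc(-c2oc3c(OC)c(OCc4ccccc4)c(OC)c(OC(=O)c4ccc(OC)cc4)c3c(=O)c2OC)cc1 | intermediate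
13 | 7-(benzyloxy)-5-hydroxy-3,6,8-trimethoxy-2-(4-methoxyphenyl)-4H-chromen-4-one | COc1ccc(-c2oc3c(OC)c(OCc4ccccc4)c(OC)c(O)c3c(=O)c2OC)cc1 | intermediate
14 | 5,7-dihydroxy-3,6,8-trimethoxy-2-(4-methoxyphenyl)-4H-chromen-4-one | COc1ccc(-c2oc3c(OC)c(O)c(OC)c(O)c3c(=O)c2OC)cc1 | target

## Step count and risk

Total step count: 9. Longest linear sequence: 9 steps (1 to 14); 6 and 9 enter as purchased building blocks.

**Step 7 (key step).** Two processes are most likely to fail. First, the acyl chloride carbon of 8 lies between two ortho acyloxy groups, so attack by the bulky ylide may be slow enough for acyl transfer from the aryl esters to the ylide to compete, which would strip the esters. Second, the stabilised, fully substituted ylide 11 may olefinate the ester carbonyl only sluggishly, so that it degrades on prolonged heating or hydrolyses on work-up instead of closing the ring.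

The fallback sets out from diol 4 and builds ring C by enolate acyl transfer instead of by a phosphorus ylide. Houben–Hoesch acylation of 4 with methoxyacetonitrile (ZnCl2, HCl, Et2O, 0 °C; then aqueous hydrolysis) at its only free ring position should give 1-[4-(benzyloxy)-2,6-dihydroxy-3,5-dimethoxyphenyl]-2-methoxyethan-1-one F1. Acylation of both phenols with 6 (pyridine, DMAP, CH2Cl2) gives 5-(benzyloxy)-4,6-dimethoxy-2-(methoxyacetyl)-1,3-phenylene bis(4-methoxybenzoate) F2. Baker–Venkataraman rearrangement (LiN(SiMe3)2, THF, −20 °C to rt) moves one 4-methoxybenzoyl group to the methoxy-bearing carbon, giving 3-(benzyloxy)-5-hydroxy-2,4-dimethoxy-6-[2-methoxy-3-(4-methoxyphenyl)-3-oxopropanoyl]phenyl 4-methoxybenzoate F3. Acid-catalysed cyclodehydration (TsOH, toluene, 80 °C) then closes ring C and comes back to the route at 12.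

**Step 4.** The carboxylation is reversible, so decarboxylation on acidification or warming is the main danger, together with oxidative degradation of the electron-rich phenoxide at the reaction temperature.

The fallback sets out from dibromide 3 and introduces the carbon before the oxygens. Deprotonation of the single ring C–H between the two bromines (LiN(iPr)2, THF, −78 °C) and quenching with CO2 should give 4-(benzyloxy)-2,6-dibromo-3,5-dimethoxybenzoic acid F4. Twofold copper-catalysed hydroxylation assisted by the ortho carboxylate (CuI, KOH, H2O, 100 °C; then cold aq. HCl) would come back to the route at 5.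

**Step 5.** Anhydride formation at the carboxyl group can compete with phenol acylation, the second acylation at a phenol flanked by a methoxy and a carboxyl group may stay incomplete, and the electron-rich salicylic acid may decarboxylate in base.

The fallback sets out from diol 4 and carries the carboxyl carbon as an aldehyde until the esters are in place. Magnesium-mediated ortho-formylation (MgCl2, Et3N, paraformaldehyde, MeCN, reflux) should give 4-(benzyloxy)-2,6-dihydroxy-3,5-dimethoxybenzaldehyde F5. Acylation with 6 (pyridine, DMAP, CH2Cl2) gives 5-(benzyloxy)-2-formyl-4,6-dimethoxy-1,3-phenylene bis(4-methoxybenzoate) F6. Pinnick oxidation (NaClO2, NaH2PO4, 2-methyl-2-butene, t-BuOH/THF/H2O, rt) comes back to the route at 7.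

**Step 3.** The twofold coupling may stop after the first C–O bond, the intermediate phenoxide may couple with remaining aryl bromide to diaryl ethers, hydrodebromination may compete, and the product may oxidise in air during work-up.

The fallback sets out from dibromide 3 and makes the C–O bonds by oxidation of C–B bonds. Twofold Miyaura borylation (B2pin2, PdCl2(dppf), KOAc, 1,4-dioxane, 90 °C) should give 2,2'-[5-(benzyloxy)-4,6-dimethoxy-1,3-phenylene]bis(4,4,5,5-tetramethyl-1,3,2-dioxaborolane) F7. Oxidation with H2O2 and NaOH in THF/H2O at 0 °C comes back to the route at 4.

## Further compounds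

F1 | step 7 | 1-[4-(benzyloxy)-2,6-dihydroxy-3,5-dimethoxyphenyl]-2-methoxyethan-1-one | COCC(=O)c1c(O)c(OC)c(OCc2ccccc2)c(OC)c1O
F2 | step 7 | 5-(benzyloxy)-4,6-dimethoxy-2-(methoxyacetyl)-1,3-phenylene bis(4-methoxybenzoate) | COCC(=O)c1c(OC(=O)c2ccc(OC)cc2)c(OC)c(OCc2ccccc2)c(OC)c1OC(=O)c1ccc(OC)cc1
F3 | step 7 | 3-(benzyloxy)-5-hydroxy-2,4-dimethoxy-6-[2-methoxy-3-(4-methoxyphenyl)-3-oxopropanoyl]phenyl 4-methoxybenzoate (racemic, enolisable) | COc1ccc(cc1)C(=O)C(OC)C(=O)c1c(O)c(OC)c(OCc2ccccc2)c(OC)c1OC(=O)c1ccc(OC)cc1
F4 | step 4 | 4-(benzyloxy)-2,6-dibromo-3,5-dimethoxybenzoic acid | COc1c(Br)c(C(O)=O)c(Br)c(OC)c1OCc1ccccc1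
F5 | step 5 | 4-(benzyloxy)-2,6-dihydroxy-3,5-dimethoxybenzaldehyde | COc1c(O)c(C=O)c(O)c(OC)c1OCc1ccccc1
F6 | step 5 | 5-(benzyloxy)-2-formyl-4,6-dimethoxy-1,3-phenylene bis(4-methoxybenzoate) | COc1ccc(cc1)C(=O)Oc1c(OC)c(OCc2ccccc2)c(OC)c(OC(=O)c2ccc(OC)cc2)c1C=O
F7 | step 3 | 2,2'-[5-(benzyloxy)-4,6-dimethoxy-1,3-phenylene]bis(4,4,5,5-tetramethyl-1,3,2-dioxaborolane) | COc1c(B2OC(C)(C)C(C)(C)O2)cc(B2OC(C)(C)C(C)(C)O2)c(OC)c1OCc1ccccc1
A1 | alternative 1 | 5,7-bis(benzyloxy)-3,6-dimethoxy-2-(4-methoxyphenyl)-4H-chromen-4-one | COc1ccc(-c2oc3cc(OCc4ccccc4)c(OC)c(OCc4ccccc4)c3c(=O)c2OC)cc1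
A2 | alternative 1 | 3,5-bis(benzyloxy)-4-methoxy-2-(trimethylsilyl)phenyl trifluoromethanesulfonate | C[Si](C)(C)c1c(OS(=O)(=O)C(F)(F)F)cc(OCc2ccccc2)c(OC)c1OCc1ccccc1
A3 | alternative 1 | (2Z)-2,3-dimethoxy-3-(4-methoxyphenyl)prop-2-enoic acid | CO/C(c1ccc(OC)cc1)=C(\OC)C(O)=O
A4 | alternative 2 | 7-(benzyloxy)-5-hydroxy-6,8-dimethoxy-2-(4-methoxyphenyl)-4H-chromen-4-one | COc1ccc(-c2cc(=O)c3c(O)c(OC)c(OCc4ccccc4)c(OC)c3o2)cc1
A5 | alternative 2 | 5-(benzyloxy)-2-iodo-4,6-dimethoxybenzene-1,3-diol | COc1c(O)c(I)c(O)c(OC)c1OCc1ccccc1
A6 | alternative 2 | 1-ethynyl-4-methoxybenzene | COc1ccc(C#C)cc1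
A7 | alternative 2 | carbon monoxide | [C-]#[O+]
A8 | alternative 3 | 7-(benzyloxy)-5-bromo-3,6,8-trimethoxy-2-(4-methoxyphenyl)-4H-chromen-4-one | COc1ccc(-c2oc3c(OC)c(OCc4ccccc4)c(OC)c(Br)c3c(=O)c2OC)cc1
A9 | alternative 3 | 1-[4-(benzyloxy)-2,6-dibromo-3,5-dimethoxyphenyl]-2-methoxy-3-(4-methoxyphenyl)propane-1,3-dione (racemic, enolisable) | COC(C(=O)c1ccc(OC)cc1)C(=O)c1c(Br)c(OC)c(OCc2ccccc2)c(OC)c1Br
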